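Numbering used throughout: bornane atoms are C1 (quaternary bridgehead carrying methyl C10), C2 (oxygen-bearing), C3 (CH2), C4 (bridgehead CH), C5 (CH2), C6 (CH carrying the benzylic CH2) and C7 (CMe2 bridge). Arene atoms are C1′ (benzylic CH2), C2′ (ether oxygen), C3′ (formyl), C4′ (OH), C5′ (3-methylbutanoyl) and C6′ (OH). Compound numbers are those of the steps below.

## Analysis of the target

The target is a tetracycle. A fully substituted phloroglucinol ring (ring A) is joined through a seven-membered oxepine (ring B: O–C2–C1–C6–CH2–C1′–C2′) to a bornane (rings C and D). It has four stereocentres: C1 (R), C2 (S), C4 (R) and C6 (S). C1 and C4 are bridgeheads and fix each other. The oxygen on C2 and the CH2 on C6 are both endo (anti to C7) and lie about 2.8 Å apart, which is the spacing of two ortho substituents on benzene, so ring B can only exist in this endo,endo arrangement. The sensitive groups are the aldehyde, the two phenols chelated to carbonyl groups, the electron-rich arene, and the secondary bornyl aryl ether at C2, which can ionise with Wagner–Meerwein shift under strong Lewis acids. The synthesis is hard for three reasons: C6 of a bornane is not activated by any camphor functionality; the quaternary C1 is flanked by C2, C6 and C7; and on ring A the formyl group must sit next to the ether oxygen while the acyl group sits between the phenols. The strategy rests on one feature: if C3 is deleted, C1, C2, C4 and C7 form a cyclobutanone bridged by C5–C6, a bicyclo[2.1.1]hexan-5-one. That is the crossed [2+2] adduct of a keteniminium ion (C2=C4) with a tetrasubstituted alkene (C1=C7), so only C6 has to be made as a stereocentre in an open chain.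

## Retrosynthetic reasoning

**32 to 31.** The two phenols are unmasked last. Both methoxy groups of 31 are ortho to a carbonyl group, so they can be cleaved under chelation control, while the ring ether cannot be attacked by substitution at its neopentyl-type carbon.

**31 to 29 and 30, then 29 to 27.** The C5′–acyl and C3′–formyl bonds are cut in that order. Ring A of 27 has only two free positions, so only the first substitution needs site control. C3′ is para to the coplanar C6′ methoxy group and is not buttressed, so the first electrophile is expected there, and it must therefore be the formyl carbon. The acyl chloride 30 then has one position left.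

**27 to 26.** The aryl C2′–O bond is cut. The bromine that this needs can be carried from the first step, and the rigid bornane holds the endo oxygen and C2′ at bonding distance, so a copper-catalysed closure of ring B is favourable.

**26 to 25.** The C2–H bond is cut back to the ketone. The forward step must deliver hydride to the exo face, and the 6-endo arylmethyl group should make the endo face the more hindered one.

**25 to 23.** C3 is removed. The strained cyclobutanone 23 should accept one carbon on the side of the less substituted bridgehead C4, which places the carbonyl next to the quaternary C1 as in camphor.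

**23 to 20 (key disconnection).** The bonds C1–C2 and C4–C7 are cut. This opens both carbocycles at once and leaves the acyclic amide 20 with a single stereocentre (C6). Forward, the keteniminium ion must add across the tetrasubstituted alkene in the crossed sense and on the face dictated by C6.

**20 to 17 and 18.** The bond between the α- and β-carbons of the amide is cut. The acetamide 18 brings two chain carbons and the pyrrolidine amide in one alkylation of the iodide 17, and the stereocentre is not involved.

**17 to 16 to 15, then 15 to 13 and 5.** The iodide comes from the alcohol 16, and this from the imide 15 by reductive removal of the auxiliary. The stereocentre is cut at its bond to the benzylic carbon: an auxiliary-controlled alkylation of the imide 13 with the benzylic bromide 5 sets it, at a carbon that is α to a carbonyl only at this stage.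

**13 to 10 and 11, then 10 to 9 to 6 and 7.** The acid 10 is attached to the auxiliary 11. Its β,γ-double bond is fixed by making the sp2–sp3 bond between the alkenyl bromide 7 and the zinc enolate derived from 6. Dehydration or deconjugation routes would give mixtures of alkene isomers.

**5 to 4 to 3 to 1.** The benzylic bromide comes from the alcohol and the aldehyde, and the aldehyde from formylation of 1 next to bromine.

## Alternatives that were turned down

**Alternative 1:** The C2–O bond is traced back to a C2–H bond and the skeleton is taken from the chiral pool.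
- Key step: (1S,4S)-camphor A3 (the less common enantiomer, because its carbonyl carbon becomes C6) would be homologated to the 6-endo hydroxymethyl bornane A2. Its hypoiodite, made with PhI(OAc)2 and I2 and photolysed, gives an alkoxy radical that takes the endo hydrogen of C2 through a six-membered transition state. Oxidation and ring closure give the oxolane A1.
- For it: C1, C4 and C6 come from camphor, and the C2–O bond is necessarily endo because the oxygen is delivered from the endo CH2. On that point it is stronger than the hydride reduction of step 13.
- Against it: in A1 the oxygen is bonded directly to the C6 CH2 group, whereas the target has two arene carbons between them. A1 would have to be reopened at its primary C–O bond, and both the CH2–aryl and O–aryl bonds would still have to be made. The alkoxy radical can also reach a C10 hydrogen (also a 1,5 relationship). The C2 radical is oxidised through a 2-bornyl cation that is prone to rearrangement. Hydroboration of the methylene derivative of A3 would give the exo, not the endo, CH2OH.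
- Comparison: the chosen route carries the C6–CH2–aryl bond from its first C–C bond formation and opens no ring again. It gives up chiral-pool certainty for one auxiliary-controlled alkylation.

**Alternative 2:** Ring B is cut at both C1′–CH2 and C2′–O.
- Key step: the aryl iodide A5 (methyl 2-iodo-4,6-dimethoxybenzoate) and the bromo alcohol A6 (2-endo-hydroxy-6-endo-bromomethyl bornane) react under Pd(OAc)2, tri(2-furyl)phosphine, norbornene and Cs2CO3. The aryl–palladium species is alkylated at its free ortho carbon by the bromide and then closed at the ipso carbon by the alkoxide, giving A4.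
- For it: it is the most convergent plan, and the ester fixes the site of the later formyl carbon by construction. On that point it is stronger than the site-selective formylation of step 15.
- Against it: A6 already contains the whole stereochemical problem (an enantiopure bornane with endo groups on C2 and C6), so the difficulty is moved, not solved. The β-branched primary bromide on the concave endo face is a poor partner for the substitution-type oxidative addition to the palladacycle. A palladium alkoxide of a secondary alcohol with a β-hydrogen tends to eliminate to the ketone before a seven-membered C–O reductive elimination. The ester must later be reduced to the aldehyde.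
- Comparison: two uncertain bond formations are coupled in one catalytic cycle. The chosen route makes ring B by a single preorganised C–O coupling after the skeleton is secure.

**Alternative 3:** The bonds C1–C2 and C3–C4 are cut, so that the bornane and ring B form together.
- Key step: the cyclopentadiene A8 (a 2-arylmethyl-1,5,5-trimethylcyclopentadiene whose arene carries an (E)-β-aryloxyacrylate) would add its tethered dienophile under a chiral oxazaborolidinium triflimide (type 2 intramolecular Diels–Alder), giving the born-5-ene A7 with the ester exo on C3.
- For it: two rings, two C–C bonds and the absolute configuration come from one catalytic step without an auxiliary. The CMe2 carbon blocks 1,5-hydrogen shifts of the diene. The C2–O bond is endo by the tether, so no ketone reduction is needed. On step count to the skeleton and on C2 it is stronger.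
- Against it: the β-aryloxyacrylate is a push–pull, deactivated dienophile. Its donor-substituted carbon must bond to C1, the fully substituted diene terminus next to CMe2, through a bridged transition state. Enantiocontrol by this catalyst class is established for simple intermolecular cases, not for such a tether. Afterwards the C3 ester must be excised (three or more steps) and C5=C6 hydrogenated.
- Comparison: the chosen key step also builds two rings and two C–C bonds, but between a very nucleophilic alkene and a very electrophilic cumulene held five atoms apart, and no carbon has to be removed later.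

Key step: step 11

Assumption: the compound is taken as the enantiomer drawn, (1R,2S,4R,6S) in bornane numbering. Electrophiles are assumed to attack ring A of 27 at C3′ before C5′ (as at C8 of 5,7-dialkoxychromans), which is why formylation precedes acylation.

## Route

Step 1
Reactants: 1 1-bromo-3,5-dimethoxybenzene
Product: 3 2-bromo-4,6-dimethoxybenzaldehyde, via aryl iminium salt 2 (not isolated)
Conditions: POCl3, DMF, 0 → 90 °C; then aq NaOAc
Reagents that add atoms: N,N-dimethylformamide, CN(C)C=O; water, O; phosphoryl chloride, O=P(Cl)(Cl)Cl (counter-ion of 2 only)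
Why: Vilsmeier–Haack formylation; the carbon para to one methoxy group and ortho to the other (next to bromine) is attacked in preference to the carbon between the two methoxy groups, and the iminium salt 2 is hydrolysed on work-up.

Step 2
Reactants: 3 2-bromo-4,6-dimethoxybenzaldehyde
Product: 4 (2-bromo-4,6-dimethoxyphenyl)methanol
Conditions: NaBH4, MeOH/THF, 0 °C
Reagents that add atoms: none
Why: Borohydride reduction of an aryl aldehyde; the aryl bromide and the ethers are inert.

Step 3
Reactants: 4 (2-bromo-4,6-dimethoxyphenyl)methanol
Product: 5 1-bromo-2-(bromomethyl)-3,5-dimethoxybenzene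
Conditions: PBr3, CH2Cl2, 0 °C; used directly
Reagents that add atoms: phosphorus tribromide, BrP(Br)Br
Why: Conversion of a benzylic alcohol into the bromide through its phosphite (SN2 by bromide); the electron-rich benzylic bromide is labile and is used at once.

Step 4
Reactants: 6 ethyl bromoacetate; 7 2-bromo-3-methylbut-2-ene
Product: 9 ethyl 3,4-dimethylpent-3-enoate, via Reformatsky reagent 8 (not isolated)
Conditions: Zn (Me3SiCl-activated), THF, 40 °C; then 7, Pd(dba)2 (2 mol %), P(t-Bu)3 (4 mol %), THF, rt → 50 °C
Reagents that add atoms: zinc, [Zn] (kept in intermediate 8 only)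
Why: Negishi-type coupling of a Reformatsky reagent with an alkenyl bromide; the new sp2–sp3 bond places the tetrasubstituted double bond unambiguously in the β,γ position.

Step 5
Reactants: 9 ethyl 3,4-dimethylpent-3-enoate
Product: 10 3,4-dimethylpent-3-enoic acid
Conditions: LiOH, THF/MeOH/H2O, rt; then cold 1 M HCl to pH 3
Reagents that add atoms: lithium hydroxide, [Li+].[OH-]
Why: Saponification at room temperature; hydroxide does not move the double bond into conjugation, and the brief cold acidification avoids acid-induced lactonisation onto the tetrasubstituted alkene.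

Step 6
Reactants: 10 3,4-dimethylpent-3-enoic acid; 11 (S)-4-benzyloxazolidin-2-one
Product: 13 (S)-4-benzyl-3-(3,4-dimethylpent-3-enoyl)oxazolidin-2-one, via mixed pivalic anhydride 12 (not isolated)
Conditions: t-BuCOCl, Et3N, THF, −20 °C; then LiCl, 11, −20 °C → rt
Reagents that add atoms: pivaloyl chloride, CC(C)(C)C(Cl)=O (kept in intermediate 12 only)
Why: N-Acylation of the Evans auxiliary through the mixed anhydride with LiCl/Et3N activation; no strong base is used, so the β,γ-alkene stays in place.

Step 7
Reactants: 13 (S)-4-benzyl-3-(3,4-dimethylpent-3-enoyl)oxazolidin-2-one; 5 1-bromo-2-(bromomethyl)-3,5-dimethoxybenzene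
Product: 15 (S)-4-benzyl-3-[(S)-2-(2-bromo-4,6-dimethoxybenzyl)-3,4-dimethylpent-3-enoyl]oxazolidin-2-one, via sodium dienolate 14 (not isolated)
Conditions: NaN(SiMe3)2 (1.1 equiv), THF, −78 °C; then 5 (1.5 equiv), −78 → −30 °C
Reagents that add atoms: sodium bis(trimethylsilyl)amide, C[Si](C)(C)[N-][Si](C)(C)C.[Na+] (sodium of intermediate 14 only)
Why: Evans alkylation: the chelated sodium (Z)-dienolate 14 reacts at its α-carbon (the γ-carbon is fully substituted) on the face opposite the auxiliary benzyl group, which sets the only acyclic stereocentre as S. The low temperature keeps the acidic α-hydrogen of 15 from epimerising.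

Step 8
Reactants: 15 (S)-4-benzyl-3-[(S)-2-(2-bromo-4,6-dimethoxybenzyl)-3,4-dimethylpent-3-enoyl]oxazolidin-2-one
Product: 16 (S)-2-(2-bromo-4,6-dimethoxybenzyl)-3,4-dimethylpent-3-en-1-ol
Conditions: LiBH4, MeOH (1 equiv), Et2O, 0 °C
Reagents that add atoms: none
Why: Reductive cleavage of the exocyclic imide carbonyl with LiBH4/MeOH; afterwards the stereocentre is no longer α to a carbonyl group and is configurationally safe, and the auxiliary 11 is recovered.

Step 9
Reactants: 16 (S)-2-(2-bromo-4,6-dimethoxybenzyl)-3,4-dimethylpent-3-en-1-ol
Product: 17 1-bromo-2-[(2S)-2-(iodomethyl)-3,4-dimethylpent-3-en-1-yl]-3,5-dimethoxybenzene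
Conditions: PPh3, imidazole, I2 (premixed), CH2Cl2, 0 °C → rt
Reagents that add atoms: iodine, II
Why: Appel-type iodination (SN2 at the primary carbon); the phosphine–iodine adduct is formed before the alcohol is added, so that no free iodine meets the electron-rich alkene and its homoallylic hydroxyl (iodoetherification).

Step 10
Reactants: 17 1-bromo-2-[(2S)-2-(iodomethyl)-3,4-dimethylpent-3-en-1-yl]-3,5-dimethoxybenzene; 18 1-(pyrrolidin-1-yl)ethan-1-one
Product: 20 (S)-4-(2-bromo-4,6-dimethoxybenzyl)-5,6-dimethyl-1-(pyrrolidin-1-yl)hept-5-en-1-one, via lithium enolate 19 (not isolated)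
Conditions: 18 (3.0 equiv), LDA (2.8 equiv), THF, −78 °C; then 17, DMPU, −78 °C → rt
Reagents that add atoms: lithium diisopropylamide, CC(C)[N-]C(C)C.[Li+] (lithium of intermediate 19 only)
Why: SN2 alkylation of a tertiary acetamide lithium enolate by a primary iodide, which adds both chain carbons and the pyrrolidine amide in one operation. LDA is kept in deficiency so that no free amide base deprotonates the ring carbon between bromine and methoxy; the allylic C–H of 17 lies in the alkene plane (allylic 1,3-strain), which disfavours E2.

Step 11
Reactants: 20 (S)-4-(2-bromo-4,6-dimethoxybenzyl)-5,6-dimethyl-1-(pyrrolidin-1-yl)hept-5-en-1-one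
Product: 23 (1R,2S,4S)-2-(2-bromo-4,6-dimethoxybenzyl)-1,6,6-trimethylbicyclo[2.1.1]hexan-5-one, via keteniminium triflate 21 (not isolated), via cyclobutaniminium triflate 22 (not isolated)
Conditions: Tf2O (1.2 equiv), 2,4,6-collidine (1.5 equiv), ClCH2CH2Cl (0.02 M), 0 → 80 °C; then aq NaHCO3, 60 °C
Reagents that add atoms: water, O; trifluoromethanesulfonic anhydride, O=S(=O)(OS(=O)(=O)C(F)(F)F)C(F)(F)F (triflate counter-ion of 21 and 22 only)
Why: Tf2O and collidine turn the amide into the keteniminium ion 21; its electrophilic carbon (future C2) is attacked by the proximal alkene carbon (future C1), the former α-carbon (future C4), now an enamine carbon, closes on the tertiary cation at C7, and hydrolysis of the cyclobutaniminium salt 22 gives the ketone. The closest known reaction type is the intramolecular keteniminium–alkene (and ketene–alkene) [2+2] cycloaddition in its crossed mode, which gives bridged cyclobutanones when the charge can rest on the distal alkene carbon. The five-membered ring (C1–C2–C4–C5–C6) closes in the 5-exo sense with respect to the alkene, and the four-membered ring (C1–C2–C4–C7) closes by collapse of the cation–enamine pair; the fused mode is excluded because the two-atom tether would demand a bicyclo[2.2.0]hexane. C1 is controlled by the C6 stereocentre through allylic 1,3-strain: the C6–H bond eclipses the C1=C7 bond to avoid the cis methyl on C7, so the tether and the benzyl group lie on opposite faces, and attack from the tether face leaves the benzyl group on the side of the carbonyl bridge, away from CMe2. C4 is not independent, since the cyclobutane can only bridge the five-membered ring cis. The step needs chemoselectivity for the alkene over the arene: both carbons ortho to the benzylic carbon are substituted, so Friedel–Crafts closure to a seven-membered ring is blocked, and the tetrasubstituted alkene five atoms away is the kinetically favoured partner. High dilution suppresses intermolecular reactions of 21.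

Step 12
Reactants: 23 (1R,2S,4S)-2-(2-bromo-4,6-dimethoxybenzyl)-1,6,6-trimethylbicyclo[2.1.1]hexan-5-one
Product: 25 (1R,4R,6S)-6-(2-bromo-4,6-dimethoxybenzyl)-1,7,7-trimethylbicyclo[2.2.1]heptan-2-one, via α-silyl ketone 24 (not isolated)
Conditions: Me3SiCHN2, BF3·OEt2, CH2Cl2, −78 °C; then aq NaHCO3; then 1 M HCl, THF, rt
Reagents that add atoms: trimethylsilyldiazomethane, C[Si](C)(C)C=[N+]=[N-]
Why: Lewis acid-promoted diazoalkane homologation (Tiffeneau–Demjanov type) of a strained cyclobutanone; the less substituted bridgehead C4 migrates in preference to the quaternary C1, so the new carbon becomes C3 and the carbonyl stays next to C1, and the α-silyl ketone 24 is protodesilylated by the acid. The cyclopentanone formed is far less reactive, which limits a second insertion.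

Step 13
Reactants: 25 (1R,4R,6S)-6-(2-bromo-4,6-dimethoxybenzyl)-1,7,7-trimethylbicyclo[2.2.1]heptan-2-one
Product: 26 (1R,2S,4R,6S)-6-(2-bromo-4,6-dimethoxybenzyl)-1,7,7-trimethylbicyclo[2.2.1]heptan-2-ol
Conditions: LiAlH4, Et2O, −78 → 0 °C
Reagents that add atoms: none
Why: Hydride addition under steric approach control; the 6-endo arylmethyl group should block the endo face of C2 more than the syn methyl on C7 blocks the exo face (the situation of a norbornan-2-one is restored), so hydride enters exo and gives the 2-endo alcohol (2S). The aryl bromide is not reduced at this temperature.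

Step 14
Reactants: 26 (1R,2S,4R,6S)-6-(2-bromo-4,6-dimethoxybenzyl)-1,7,7-trimethylbicyclo[2.2.1]heptan-2-ol
Product: 27 tetracyclic dimethyl ether (bornane bridged from the endo oxygen on C2 to the endo CH2 on C6 by a 4′,6′-dimethoxy-1′,2′-phenylene unit; 1R,2S,4R,6S)
Conditions: CuI (10 mol %), 3,4,7,8-tetramethyl-1,10-phenanthroline (20 mol %), Cs2CO3, toluene, 110 °C
Reagents that add atoms: none
Why: Intramolecular Ullmann-type C–O coupling of a secondary alkoxide with an aryl bromide; the rigid bornane holds the endo oxygen and C2′ at bonding distance, which closes ring B. Copper alkoxides do not undergo the β-hydride elimination that would trouble palladium here.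

Step 15
Reactants: 27 tetracyclic dimethyl ether
Product: 29 3′-formyl tetracyclic dimethyl ether, via α-chloro ether 28 (not isolated)
Conditions: Cl2CHOMe (1.1 equiv), TiCl4, CH2Cl2, −78 → 0 °C; then H2O
Reagents that add atoms: dichloromethyl methyl ether, COC(Cl)Cl; water, O
Why: Rieche formylation of a phloroglucinol triether; C3′ is para to the coplanar C6′ methoxy group and flanked by the ring oxygen, whose alkyl group points away, whereas C5′ is buttressed by the C6′ O-methyl group, so substitution should occur at C3′. The aldehyde deactivates the ring and stops a second formylation.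

Step 16
Reactants: 29 3′-formyl tetracyclic dimethyl ether; 30 3-methylbutanoyl chloride
Product: 31 3′-formyl-5′-(3-methylbutanoyl) tetracyclic dimethyl ether
Conditions: TiCl4, CH2Cl2, 0 °C → rt
Reagents that add atoms: none
Why: Friedel–Crafts acylation at C5′, the only ring position left; a second electrophilic substitution on 2,4,6-trialkoxybenzaldehydes is known from their bis-formylation and from the acylation of formylphloroglucinols, and an acylium ion is the stronger electrophile. Loss of the methyl group ortho to the aldehyde under TiCl4 would be harmless, since both methyl groups are removed in the next step.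

Step 17
Reactants: 31 3′-formyl-5′-(3-methylbutanoyl) tetracyclic dimethyl ether
Product: 32 target CNP0246493.1
Conditions: BCl3, CH2Cl2, −78 → 0 °C; then H2O
Reagents that add atoms: none
Why: Chelation-assisted cleavage of aryl methyl ethers ortho to a carbonyl group by BCl3 (chloride attacks the methyl carbon of the boron chelate); both methoxy groups qualify. The ring ether can only break by ionisation at the neopentyl-type C2 with an endo leaving group, which is slow at low temperature.

## Compound list

1 | 1-bromo-3,5-dimethoxybenzene | COc1cc(Br)cc(OC)c1 | starting material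
2 | (2-bromo-4,6-dimethoxybenzylidene)dimethyliminium dichlorophosphate | COc1cc(OC)c(C=[N+](C)C)c(Br)c1.[O-]P(=O)(Cl)Cl | intermediate
3 | 2-bromo-4,6-dimethoxybenzaldehyde | COc1cc(OC)c(C=O)c(Br)c1 | intermediate
4 | (2-bromo-4,6-dimethoxyphenyl)methanol | COc1cc(OC)c(CO)c(Br)c1 | intermediate
5 | 1-bromo-2-(bromomethyl)-3,5-dimethoxybenzene | COc1cc(OC)c(CBr)c(Br)c1 | intermediate
6 | ethyl bromoacetate | CCOC(=O)CBr | starting material
7 | 2-bromo-3-methylbut-2-ene | CC(C)=C(C)Br | starting material
8 | (2-ethoxy-2-oxoethyl)zinc bromide | CCOC(=O)C[Zn]Br | intermediate
9 | ethyl 3,4-dimethylpent-3-enoate | CCOC(=O)CC(C)=C(C)C | intermediate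
10 | 3,4-dimethylpent-3-enoic acid | CC(C)=C(C)CC(=O)O | intermediate
11 | (S)-4-benzyloxazolidin-2-one | O=C1N[C@@H](Cc2ccccc2)CO1 | starting material
12 | 3,4-dimethylpent-3-enoic pivalic anhydride | CC(C)=C(C)CC(=O)OC(=O)C(C)(C)C | intermediate
13 | (S)-4-benzyl-3-(3,4-dimethylpent-3-enoyl)oxazolidin-2-one | CC(C)=C(C)CC(=O)N1[C@@H](Cc2ccccc2)COC1=O | intermediate
14 | sodium (Z)-dienolate of 13 | CC(C)=C(C)/C=C(\[O-])N1[C@@H](Cc2ccccc2)COC1=O.[Na+] | intermediate
15 | (S)-4-benzyl-3-[(S)-2-(2-bromo-4,6-dimethoxybenzyl)-3,4-dimethylpent-3-enoyl]oxazolidin-2-one | CC(C)=C(C)[C@H](Cc1c(Br)cc(OC)cc1OC)C(=O)N1[C@@H](Cc2ccccc2)COC1=O | intermediate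
16 | (S)-2-(2-bromo-4,6-dimethoxybenzyl)-3,4-dimethylpent-3-en-1-ol | CC(C)=C(C)[C@H](Cc1c(Br)cc(OC)cc1OC)CO | intermediate
17 | 1-bromo-2-[(2S)-2-(iodomethyl)-3,4-dimethylpent-3-en-1-yl]-3,5-dimethoxybenzene | CC(C)=C(C)[C@H](Cc1c(Br)cc(OC)cc1OC)CI | intermediate
18 | 1-(pyrrolidin-1-yl)ethan-1-one | CC(=O)N1CCCC1 | starting material
19 | lithium 1-(pyrrolidin-1-yl)ethen-1-olate | C=C([O-])N1CCCC1.[Li+] | intermediate
20 | (S)-4-(2-bromo-4,6-dimethoxybenzyl)-5,6-dimethyl-1-(pyrrolidin-1-yl)hept-5-en-1-one | CC(C)=C(C)[C@H](Cc1c(Br)cc(OC)cc1OC)CCC(=O)N1CCCC1 | intermediate
21 | keteniminium triflate derived from 20 (C=C=N+ at the former amide carbon) | CC(C)=C(C)[C@H](Cc1c(Br)cc(OC)cc1OC)CC=C=[N+]1CCCC1.[O-]S(=O)(=O)C(F)(F)F | intermediate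
22 | pyrrolidinium (iminium) triflate of 23 | COc1cc(OC)c(C[C@@H]2C[C@@H]3C(=[N+]4CCCC4)[C@@]2(C)C3(C)C)c(Br)c1.[O-]S(=O)(=O)C(F)(F)F | intermediate
23 | (1R,2S,4S)-2-(2-bromo-4,6-dimethoxybenzyl)-1,6,6-trimethylbicyclo[2.1.1]hexan-5-one | COc1cc(OC)c(C[C@@H]2C[C@@H]3C(=O)[C@@]2(C)C3(C)C)c(Br)c1 | intermediate
24 | 3-trimethylsilyl derivative of 25 (both C3 epimers) | COc1cc(OC)c(C[C@@H]2C[C@@H]3C([Si](C)(C)C)C(=O)[C@@]2(C)C3(C)C)c(Br)c1 | intermediate
25 | (1R,4R,6S)-6-(2-bromo-4,6-dimethoxybenzyl)-1,7,7-trimethylbicyclo[2.2.1]heptan-2-one (benzyl 6-endo) | COc1cc(OC)c(C[C@@H]2C[C@@H]3CC(=O)[C@@]2(C)C3(C)C)c(Br)c1 | intermediate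
26 | (1R,2S,4R,6S)-6-(2-bromo-4,6-dimethoxybenzyl)-1,7,7-trimethylbicyclo[2.2.1]heptan-2-ol (OH 2-endo, benzyl 6-endo) | COc1cc(OC)c(C[C@@H]2C[C@@H]3C[C@H](O)[C@@]2(C)C3(C)C)c(Br)c1 | intermediate
27 | tetracyclic dimethyl ether (ring B closed; C3′ and C5′ unsubstituted; 4′,6′-dimethoxy) | c1c(OC)cc2c(c1OC)C[C@@H]1C[C@@H]3C[C@H](O2)[C@@]1(C)C3(C)C | intermediate
28 | 3′-[chloro(methoxy)methyl] derivative of 27 | c1c(OC)c(C(Cl)OC)c2c(c1OC)C[C@@H]1C[C@@H]3C[C@H](O2)[C@@]1(C)C3(C)C | intermediate
29 | 3′-formyl tetracyclic dimethyl ether | c1c(OC)c(C=O)c2c(c1OC)C[C@@H]1C[C@@H]3C[C@H](O2)[C@@]1(C)C3(C)C | intermediate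
30 | 3-methylbutanoyl chloride | CC(C)CC(Cl)=O | starting material
31 | 3′-formyl-5′-(3-methylbutanoyl) tetracyclic dimethyl ether | CC(C)CC(=O)c1c(OC)c(C=O)c2c(c1OC)C[C@@H]1C[C@@H]3C[C@H](O2)[C@@]1(C)C3(C)C | intermediate
32 | CNP0246493.1 (3′-formyl-4′,6′-dihydroxy-5′-(3-methylbutanoyl) tetracycle; 1R,2S,4R,6S) | CC(C)CC(=O)c1c(O)c(C=O)c2c(c1O)C[C@@H]1C[C@@H]3C[C@H](O2)[C@@]1(C)C3(C)C | target

## Step count and least certain steps

Total: 17 steps. Longest linear sequence: 14 steps (steps 4–17 from 6 and 7, or steps 1–3 and 7–17 from 1).

**Step 11 (key step).** The most likely failure is capture of the keteniminium carbon by the arene instead of the alkene: ipso attack at C1′ through a six-membered transition state, made possible by the ortho and para methoxy groups, followed by loss of a methyl group to the base. A second diversion is proton loss from the tertiary cation at C7 before the four-membered ring closes. Erosion of facial selectivity is less likely, because the competing conformer carries full allylic 1,3-strain. The fallback sets out from 17 and returns at 23; it finishes the chain as a carboxylic acid and uses the neutral ketene. Sodium diethyl malonate alkylates 17 (NaH, DMF, 60 °C) to the malonate diester F1. Saponification and thermal decarboxylation (KOH, EtOH/H2O; then 150 °C) give the heptenoic acid F2. Oxalyl chloride gives the acid chloride F3. Slow addition of F3 to Et3N in toluene at reflux forms the ketene F4, which closes thermally by the same crossed [2+2] to 23. A ketene is a much weaker electrophile toward an arene and adds in a more concerted way, at the price of a slower cycloaddition that competes with ketene dimerisation.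

**Step 13.** Hydride delivery to the endo face may compete, because both faces of C2 are hindered. The resulting exo alcohol cannot close ring B (its oxygen would be over 4 Å from the benzylic carbon). The fallback sets out from 25 and returns at 27, skipping 26; the tether, not the reagent, fixes the configuration. Palladium-catalysed hydroxylation of the aryl bromide (Pd2(dba)3, t-BuXPhos, KOH, dioxane/H2O, 100 °C) gives the phenol ketone F5. With Et3SiH and Me3SiOTf in CH2Cl2 (−40 → 0 °C) the phenol, which sits over the endo face of the carbonyl, adds to C2 and the cyclic oxocarbenium ion F6 is reduced. The silane can only add from the exo face, since the oxygen is held endo by the arene. This is an intramolecular reductive etherification.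

**Step 15.** Site selectivity between C3′–H and C5′–H may be incomplete, since both carbons are activated by three oxygens and the preference rests on sterics and conformation. The fallback sets out from 27 and returns at 29; it replaces electrophilic substitution by directed metalation. n-BuLi/TMEDA in THF at 0 °C should deprotonate C3′, where the in-plane lone pairs of the ring oxygen and of the C4′ methoxy group converge (the C6′ methoxy group is forced to turn its methyl toward C5′). The aryllithium F7 is quenched with DMF.

**Step 16.** The formyl group deactivates the ring and binds the Lewis acid, so acylation may stall, and forcing it raises the risk of ionising the C2–O bond. The fallback sets out from 29 and returns at 31; it uses no Lewis acid. Lithium 4-methylpiperazin-1-ide adds to the aldehyde to give the α-amino alkoxide F8, which protects it in the flask. n-BuLi then lithiates C5′, the only ring C–H, between two methoxy groups. Addition of 3-methylbutanal and aqueous work-up give the carbinol aldehyde F9. Dess–Martin periodinane oxidises the benzylic alcohol to 31.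

**Step 17.** The Lewis acid may cleave the ring ether by ionisation at C2 with skeletal rearrangement, in competition with O-demethylation. The fallback sets out from 29 and returns at 32; it removes the methyl groups by SN2 before the acyl group is introduced, so that no Lewis-acid demethylation is needed. NaSEt in DMF at 110 °C cleaves both methoxy groups of 29 (ortho and para to the aldehyde, hence activated as leaving phenoxides) to the dihydroxy aldehyde F10. The thiolate cannot attack the neopentyl-type C2. C-Acylation of F10 with 30 and TiCl4 (CH2Cl2, 0 °C → rt) at C5′, now between two free hydroxyls, gives 32 directly.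

## Further compounds

F1 | step 11 | diethyl 2-[(2S)-2-(2-bromo-4,6-dimethoxybenzyl)-3,4-dimethylpent-3-en-1-yl]malonate | CC(C)=C(C)[C@H](Cc1c(Br)cc(OC)cc1OC)CC(C(=O)OCC)C(=O)OCC
F2 | step 11 | (S)-4-(2-bromo-4,6-dimethoxybenzyl)-5,6-dimethylhept-5-enoic acid | CC(C)=C(C)[C@H](Cc1c(Br)cc(OC)cc1OC)CCC(=O)O
F3 | step 11 | (S)-4-(2-bromo-4,6-dimethoxybenzyl)-5,6-dimethylhept-5-enoyl chloride | CC(C)=C(C)[C@H](Cc1c(Br)cc(OC)cc1OC)CCC(Cl)=O
F4 | step 11 | (S)-4-(2-bromo-4,6-dimethoxybenzyl)-5,6-dimethylhepta-1,5-dien-1-one (ketene) | CC(C)=C(C)[C@H](Cc1c(Br)cc(OC)cc1OC)CC=C=O
F5 | step 13 | (1R,4R,6S)-6-(2-hydroxy-4,6-dimethoxybenzyl)-1,7,7-trimethylbicyclo[2.2.1]heptan-2-one | COc1cc(O)c(C[C@@H]2C[C@@H]3CC(=O)[C@@]2(C)C3(C)C)c(OC)c1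
F6 | step 13 | cyclic aryl oxocarbenium triflate (C2=O+ within ring B) | c1c(OC)cc2c(c1OC)C[C@@H]1C[C@@H]3CC(=[O+]2)[C@@]1(C)C3(C)C.[O-]S(=O)(=O)C(F)(F)F
F7 | step 15 | 3′-lithio derivative of 27 | c1c(OC)c([Li])c2c(c1OC)C[C@@H]1C[C@@H]3C[C@H](O2)[C@@]1(C)C3(C)C
F8 | step 16 | lithium α-(4-methylpiperazin-1-yl) alkoxide of 29 | c1c(OC)c(C([O-])N4CCN(C)CC4)c2c(c1OC)C[C@@H]1C[C@@H]3C[C@H](O2)[C@@]1(C)C3(C)C.[Li+]
F9 | step 16 | 3′-formyl-5′-(1-hydroxy-3-methylbutyl) tetracyclic dimethyl ether | CC(C)CC(O)c1c(OC)c(C=O)c2c(c1OC)C[C@@H]1C[C@@H]3C[C@H](O2)[C@@]1(C)C3(C)C
F10 | step 17 | 3′-formyl-4′,6′-dihydroxy tetracycle | c1c(O)c(C=O)c2c(c1O)C[C@@H]1C[C@@H]3C[C@H](O2)[C@@]1(C)C3(C)C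
A1 | alternative 1 | oxolane bridging C2 (endo O) and the CH2 on C6 of the bornane | C1[C@@H]2C[C@@H]3C[C@H](O1)[C@@]2(C)C3(C)C
A2 | alternative 1 | 6-endo-(hydroxymethyl)bornane (target numbering) | OC[C@@H]1C[C@@H]2CC[C@@]1(C)C2(C)C
A3 | alternative 1 | (1S,4S)-camphor | O=C1C[C@@H]2CC[C@@]1(C)C2(C)C
A4 | alternative 2 | tetracyclic dimethyl ether with a methyl ester on C3′ | c1c(OC)c(C(=O)OC)c2c(c1OC)C[C@@H]1C[C@@H]3C[C@H](O2)[C@@]1(C)C3(C)C
A5 | alternative 2 | methyl 2-iodo-4,6-dimethoxybenzoate | COC(=O)c1c(I)cc(OC)cc1OC
A6 | alternative 2 | 2-endo-hydroxy-6-endo-(bromomethyl)bornane | BrC[C@@H]1C[C@@H]2C[C@H](O)[C@@]1(C)C2(C)C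
A7 | alternative 3 | oxepine-bridged born-5-ene with a 3-exo methyl ester | c1c(OC)cc2c(c1OC)CC1=C[C@@H]3[C@@H](C(=O)OC)[C@H](O2)[C@@]1(C)C3(C)C
A8 | alternative 3 | methyl (E)-3-{3,5-dimethoxy-2-[(2,3,3-trimethylcyclopenta-1,4-dien-1-yl)methyl]phenoxy}acrylate | CC1=C(Cc2c(OC)cc(OC)cc2O/C=C/C(=O)OC)C=CC1(C)C
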